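**Plan**
- Retrosynthesis: C3–H of the target is traced back to C3–Br. Both ring bonds of pyranone C3 (C2–C3 and C3–C4) are then cut, so that C3 leaves as dibromocarbene and the pyranone contracts to the furan ring of 2-aryl-3-silyloxybenzofuran 6.
- Enabling feature: in the pyranone ring C3 is a lone CH between the aryl-bearing C2 and the C4 carbonyl. It is therefore exactly one carbon inserted into the C2=C3 enol-ether bond of a benzofuran with the aryl group on C2 and oxygen on C3.
- Benzofuranone 5 is cut at O1–C2 (phenoxide displacing a benzylic bromide) and at the aryl–carbonyl bond (acylation of 2,3,4-trimethoxyphenol with homoveratric acid).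
- Forward: both arenes are bought. The aryl ketone bond is made first, the five-membered furanone ring is closed second, carbene insertion enlarges it to the six-membered pyranone ring, and the bromine is removed last.
- Stereochemistry: the target has no stereocentre. The stereocentres of 4, 5 and 8 are racemic, transient and end as sp2 carbons.

Key step: step 5

Remarks on the chemistry:
- The target is achiral, so no enantiocontrol is needed.
- The enol is carried as its tert-butyldimethylsilyl ether, because it has to survive potassium tert-butoxide and chromatography.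
- In step 1 BF3·OEt2 is the Lewis-acidic medium and is washed out at work-up; the condensation itself releases only water.

**Step 1**
Reactants: 1 2,3,4-trimethoxyphenol; 2 homoveratric acid
Product: 3 2-(3,4-dimethoxyphenyl)-1-(2-hydroxy-3,4,5-trimethoxyphenyl)ethan-1-one
Conditions: BF3·OEt2 (neat), 85 °C; then aq. NaOAc
Reagents that add atoms: none
Why: Friedel–Crafts acylation of an electron-rich phenol with an arylacetic acid in BF3·OEt2 is the standard deoxybenzoin synthesis, and here it should go to C6 of 1, the only free position ortho to the hydroxyl group (para is blocked), where the ketone is held by chelation and no methoxy group lies ortho to the carbonyl to be cleaved.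

**Step 2**
Reactants: 3 2-(3,4-dimethoxyphenyl)-1-(2-hydroxy-3,4,5-trimethoxyphenyl)ethan-1-one
Product: 4 2-bromo-2-(3,4-dimethoxyphenyl)-1-(2-hydroxy-3,4,5-trimethoxyphenyl)ethan-1-one (racemic, used crude after filtration)
Conditions: CuBr2 (2.1 equiv), EtOAc/CHCl3 (1:1), reflux
Reagents that add atoms: copper(II) bromide, [Cu+2].[Br-].[Br-]
Why: Copper(II) bromide brominates ketones through their enol and is known to leave free phenols and activated arenes untouched (selective α-bromination of hydroxyaryl ketones), and the methylene of 3, flanked by carbonyl and aryl, is the most readily enolised position.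

**Step 3**
Reactants: 4 2-bromo-2-(3,4-dimethoxyphenyl)-1-(2-hydroxy-3,4,5-trimethoxyphenyl)ethan-1-one
Product: 5 2-(3,4-dimethoxyphenyl)-5,6,7-trimethoxy-1-benzofuran-3(2H)-one (racemic)
Conditions: NaOAc (3 equiv), degassed EtOH, reflux, Ar
Reagents that add atoms: none
Why: Intramolecular Williamson etherification, in which the ortho phenoxide displaces the activated α-keto benzylic bromide in a 5-exo-tet closure (the classical coumaranone synthesis), while the weak acetate base and exclusion of air keep the acidic C2–H of 5 from enolate-mediated autoxidation or C-alkylation.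

**Step 4**
Reactants: 5 2-(3,4-dimethoxyphenyl)-5,6,7-trimethoxy-1-benzofuran-3(2H)-one
Product: 6 tert-butyl{[2-(3,4-dimethoxyphenyl)-5,6,7-trimethoxy-1-benzofuran-3-yl]oxy}dimethylsilane
Conditions: TBSOTf (1.2 equiv), Et3N (2 equiv), CH2Cl2, 0 °C, Ar
Reagents that add atoms: tert-butyldimethylsilyl trifluoromethanesulfonate, CC(C)(C)[Si](C)(C)OS(=O)(=O)C(F)(F)F
Why: Soft enolisation with a silyl triflate and an amine base is standard silyl enol ether formation, and it is regiospecific and favourable here because 5 has a single, acidic α-hydrogen (C2–H) and O-silylation makes the furan ring aromatic.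

**Step 5**
Reactants: 6 tert-butyl{[2-(3,4-dimethoxyphenyl)-5,6,7-trimethoxy-1-benzofuran-3-yl]oxy}dimethylsilane; 7 bromoform
Product: 10 3-bromo-2-(3,4-dimethoxyphenyl)-6,7,8-trimethoxy-4H-chromen-4-one, via gem-dibromocyclopropane 8 (not isolated), via 4-silyloxyflavylium bromide 9 (not isolated)
Conditions: KOtBu (3 equiv, slow addition) to 6 and CHBr3 (3 equiv), toluene/hexane, −20 °C → rt, Ar; then 1 M HCl, THF, rt
Reagents that add atoms: none
Why: Proposed new method: singlet dibromocarbene, formed from bromoform by α-elimination, should add in a concerted [2+1] fashion to the C2=C3 bond of 6, the most electron-rich π bond of the molecule because it carries the ring oxygen, the silyloxy group and the aryl group, to give the cis-fused gem-dibromocyclopropane 8. In 8 the endo bromide is aligned for the disrotatory 2π electrocyclic cyclopropyl-to-allyl opening, which breaks the former C2–C3 bond with loss of bromide and is driven by strain release and by formation of the aromatic 4-silyloxyflavylium ion of 9, stabilised by O1, the silyloxy oxygen and the aryl group; bromide or the acidic work-up then takes the silyl group off oxygen and leaves the C4 carbonyl of 10. The closest known reaction types are the dihalocarbene ring enlargement of cyclic silyl enol ethers to α-halo enones and the Ciamician–Dennstedt conversion of indoles into 3-haloquinolines, neither of which has been shown on a 3-silyloxybenzofuran. The three-membered ring closes by cheletropic addition, and the six-membered pyranone ring arises by insertion of the carbene carbon (ring enlargement), so no separate cyclisation is needed. The two stereocentres of 8 are transient, necessarily cis and racemic, and both return to sp2, so nothing has to be controlled. The step needs chemoselectivity for the enol-ether bond over the two methoxylated arenes and survival of the Si–O bond until the carbene has added; the much higher nucleophilicity of the doubly oxygenated alkene, the tert-butyldimethylsilyl group and the slow addition of base at low temperature should secure both.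

**Step 6**
Reactants: 10 3-bromo-2-(3,4-dimethoxyphenyl)-6,7,8-trimethoxy-4H-chromen-4-one
Product: 11 2-(3,4-dimethoxyphenyl)-6,7,8-trimethoxy-4H-chromen-4-one
Conditions: Pd(OAc)2 (5 mol%), PPh3 (15 mol%), HCO2Na (3 equiv), DMF, 80 °C
Reagents that add atoms: none
Why: Palladium-catalysed formate hydrodehalogenation, in which Pd(0) inserts into the activated C3–Br bond of the α-bromo enone, formate exchanges for bromide and loses CO2 to give a palladium hydride, and reductive elimination forms C3–H, without touching the pyranone double bond or the aryl methyl ethers as heterogeneous hydrogenation might.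

**Compound list**
1 | 2,3,4-trimethoxyphenol | COc1ccc(O)c(OC)c1OC | starting material
2 | homoveratric acid, (3,4-dimethoxyphenyl)acetic acid | COc1ccc(CC(=O)O)cc1OC | starting material
3 | 2-(3,4-dimethoxyphenyl)-1-(2-hydroxy-3,4,5-trimethoxyphenyl)ethan-1-one | COc1ccc(CC(=O)c2cc(OC)c(OC)c(OC)c2O)cc1OC | intermediate
4 | 2-bromo-2-(3,4-dimethoxyphenyl)-1-(2-hydroxy-3,4,5-trimethoxyphenyl)ethan-1-one (racemic) | COc1ccc(C(Br)C(=O)c2cc(OC)c(OC)c(OC)c2O)cc1OC | intermediate
5 | 2-(3,4-dimethoxyphenyl)-5,6,7-trimethoxy-1-benzofuran-3(2H)-one (racemic, C2 configurationally labile) | COc1ccc(C2Oc3c(OC)c(OC)c(OC)cc3C2=O)cc1OC | intermediate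
6 | tert-butyl{[2-(3,4-dimethoxyphenyl)-5,6,7-trimethoxy-1-benzofuran-3-yl]oxy}dimethylsilane | COc1ccc(-c2oc3c(OC)c(OC)c(OC)cc3c2O[Si](C)(C)C(C)(C)C)cc1OC | intermediate
7 | bromoform | BrC(Br)Br | starting material
8 | 1,1-dibromo-6b-[(tert-butyldimethylsilyl)oxy]-1a-(3,4-dimethoxyphenyl)-3,4,5-trimethoxy-1a,6b-dihydro-1H-cyclopropa[b][1]benzofuran (racemic, cis-fused; formed in the flask, not isolated) | COc1ccc(cc1OC)C12Oc3c(OC)c(OC)c(OC)cc3C1(O[Si](C)(C)C(C)(C)C)C2(Br)Br | intermediate
9 | 3-bromo-4-[(tert-butyldimethylsilyl)oxy]-2-(3,4-dimethoxyphenyl)-6,7,8-trimethoxychromenylium bromide (formed in the flask, not isolated) | COc1ccc(cc1OC)-c1[o+]c2c(OC)c(OC)c(OC)cc2c(O[Si](C)(C)C(C)(C)C)c1Br.[Br-] | intermediate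
10 | 3-bromo-2-(3,4-dimethoxyphenyl)-6,7,8-trimethoxy-4H-chromen-4-one | COc1ccc(-c2oc3c(OC)c(OC)c(OC)cc3c(=O)c2Br)cc1OC | intermediate
11 | 2-(3,4-dimethoxyphenyl)-6,7,8-trimethoxy-4H-chromen-4-one (CNP0388881.0) | COc1ccc(-c2cc(=O)c3cc(OC)c(OC)c(OC)c3o2)cc1OC | target

**Step count and risks**
Total step count: 6. Longest linear sequence: 6 steps (1 or 2 → 11).

Steps most likely to fail:

Step 5. The carbene may fail to add to the hindered, aromatic enol-ether bond. Alkoxide may also cleave the Si–O bond first, so that the free enolate is dibromomethylated at carbon instead of enlarged, or it may open the newly formed pyranone by conjugate addition. The fallback uses known flavone chemistry, sets out from 1 and comes back to the route at 11. Phenol 1 is acetylated with acetic acid in BF3·OEt2 to 1-(2-hydroxy-3,4,5-trimethoxyphenyl)ethan-1-one F1. Claisen–Schmidt condensation of this ketone with commercial 3,4-dimethoxybenzaldehyde (KOH, EtOH) should give (E)-3-(3,4-dimethoxyphenyl)-1-(2-hydroxy-3,4,5-trimethoxyphenyl)prop-2-en-1-one F2. Oxidative cyclisation of the 2'-hydroxychalcone with catalytic iodine in DMSO at 130 °C (oxa-Michael closure, then dehydrogenation) should give 11 directly.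

Step 2. Electrophilic bromination of one of the two methoxylated rings may compete with bromination of the enol. Premature ring closure under the acidic conditions may be followed by a second bromination at C2. The fallback sets out from 3 and comes back at 5, replacing steps 2 and 3. The phenol is masked with Ac2O/pyridine as 2-[2-(3,4-dimethoxyphenyl)acetyl]-4,5,6-trimethoxyphenyl acetate F3, which deactivates ring A and prevents early closure. The ketone is brominated with phenyltrimethylammonium tribromide in THF to 2-[2-bromo-2-(3,4-dimethoxyphenyl)acetyl]-4,5,6-trimethoxyphenyl acetate F4. K2CO3 in MeOH under argon then removes the acetate, and the released phenoxide closes the furanone ring to 5.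

Step 1. Acylation may occur at the other free position of the phenol (C5, activated by the 2- and 4-methoxy groups). The arylacetic acid may acylate its own dimethoxyphenyl ring, or O-acylation may fail to migrate to carbon. The fallback sets out from 2 and comes back at 3. Commercial 1,2,3,4-tetramethoxybenzene, whose two free positions are equivalent, is acylated with 2 under TFAA/H3PO4 to 2-(3,4-dimethoxyphenyl)-1-(2,3,4,5-tetramethoxyphenyl)ethan-1-one F5. BCl3 in CH2Cl2 (−78 → 0 °C) then cleaves only the methoxy group ortho to the carbonyl, by chelation, to give 3.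

**Further compounds**
F1 | step 5 | 1-(2-hydroxy-3,4,5-trimethoxyphenyl)ethan-1-one | CC(=O)c1cc(OC)c(OC)c(OC)c1O
F2 | step 5 | (E)-3-(3,4-dimethoxyphenyl)-1-(2-hydroxy-3,4,5-trimethoxyphenyl)prop-2-en-1-one | COc1ccc(/C=C/C(=O)c2cc(OC)c(OC)c(OC)c2O)cc1OC
F3 | step 2 | 2-[2-(3,4-dimethoxyphenyl)acetyl]-4,5,6-trimethoxyphenyl acetate | COc1ccc(CC(=O)c2cc(OC)c(OC)c(OC)c2OC(C)=O)cc1OC
F4 | step 2 | 2-[2-bromo-2-(3,4-dimethoxyphenyl)acetyl]-4,5,6-trimethoxyphenyl acetate (racemic) | COc1ccc(C(Br)C(=O)c2cc(OC)c(OC)c(OC)c2OC(C)=O)cc1OC
F5 | step 1 | 2-(3,4-dimethoxyphenyl)-1-(2,3,4,5-tetramethoxyphenyl)ethan-1-one | COc1ccc(CC(=O)c2cc(OC)c(OC)c(OC)c2OC)cc1OC
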